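(The earlier runs and the new flask were generated by integration for substances that don't exist, and the scatter is random.)

You are handed no constants, so you must get them from a count and from the two earlier runs.

| flask | electrophile | free base | protonated nucleophile | remark | time |
|---|---|---|---|---|---|
| dawn | 0.75 M | 1.65 M | 1.35 M | run made earlier |  |
| spring | 1.1 M | 1.65 M | 1.35 M | run made earlier |  |
| flask | 1.5 M | 1.65 M | 1.35 M |  | 2.0 h |

- dawn (time / min: electrophile / %, target / %): 15.0: 68, 20; 40.0: 42, 37; 80.0: 23, 52; 120: 15, 61
- spring (time / min: electrophile / %, target / %): 10.0: 79, 14; 20.0: 64, 23; 50.0: 40, 38; 120: 23, 51

(each reading ± 1.5 percentage points)

- what has gone from electrophile into another species counts as reacted, even if it can come back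
- the earlier runs do not show how much of nucleophile is bound; that part of a forecast is a guess

- part of the electrophile that has reacted at 2.0 h
- share of the unused nucleophile that is free and not bound as protonated nucleophile, at 2.0 h

Begin with the count. Take it that each target sets one acid free and that each protonated nucleophile brings one along. Suppose too that free base takes up acid first, a supposition and not a reading. Free base then first frees the charged protonated nucleophile, which leaves 0.300 M of spare base. Once that is used up, every target costs two free nucleophiles: one used and one bound. Free nucleophile is then the free base charged minus twice the target, so target has a ceiling, half the free base charged, 0.825 M. In this flask that is 55.0% of the electrophile charged, which on this count makes free base the limiting reagent.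

Now the rate. Target made per minute up to the first dawn reading, divided by the mean electrophile and the mean free nucleophile of that stretch, reads as a rate constant of 0.0124 M⁻¹ min⁻¹. Electrophile also has a second fork: what was lost but is not target came to 24.0% at dawn and 26.0% in spring, at 120 min, a mean of 25.0%. Setting that aside and integrating to 2.0 h, a rough step that uses the count's free nucleophile from the very start, gives 0.697 M of target, so 71.5% reacted.

The weak link is that side share, which read higher at the larger charge. The two shares differ by 2 percentage points on readings scattered by 1.5 points, so the trend is a tentative one, but carried on to this flask's charge it gives 28.3%. Target is then 0.682 M, so I commit to 73.8% reacted and 42.7% free, the second figure a guess that rests on the supposed order of uptake.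

The forecast, at 65% reacted and 40% free on the view that “released acid is pulling nucleophile back into its protonated form”, stands below my figure for reacted electrophile.

The flask gives 73.8% reacted and 38.3% free.

    electrophile + nucleophile → acid set free + target (k = 0.0130 M⁻¹ min⁻¹)
    nucleophile + acid set free ⇌ protonated nucleophile, settled at all times (K = 370 M⁻¹)
    acid set free + free base ⇌ salt of the base, settled at all times (K = 10000 M⁻¹)
    acid set free + target → side product (k = 0.00590 M⁻¹ min⁻¹)
    electrophile ⇌ dormant form (K = 1.10, k = 0.00940 min⁻¹)

At 2.00 h this flask's target stands at 45.3% of the electrophile charged, under the ceiling of 55.0%, with 2.25% of the charged free base still free. In the neighbour charged with 0.66 M of free base, the same count puts the ceiling at 22.0% of the electrophile charged, and at 2.00 h that neighbour holds 21.0% as target.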